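Everything rests on making ring A last, as an arene grown onto an alkynyl ketone. Ring A is a resorcinol whose oxygens sit on C7 and C8a, with the heptyl chain on C5 and the C4 carbonyl on C4a; a buta-1,3-diene oxygenated twice at C1 and once at C3 adds across a heptyl ynone to give exactly this pattern. One cycloaddition–aromatization forms C4a–C8a and C5–C6 and delivers both phenols next to the finished aryl ketone. The dienophile carries ring B as a 6,8-bis(benzyloxy)isocoumarin, an enol lactone that hides the C2 ketone and the carboxylic acid. Lactone opening, hydrogenolysis and enantiomer separation at the labile C2 hemiketal then give the target.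

Key step: step 8

Remark on the chemistry: C2 is a hemiketal carbon that can epimerize by ring opening to the 1,3-diketone, so the material is carried as the racemate, (2R) is selected in the last step, and the free acid is assumed to hold its configuration when handled cold, near neutral and stored as a solid.

Step 1
Reactants: 1 methyl orsellinate (methyl 2,4-dihydroxy-6-methylbenzoate)
Product: 2 methyl 2,4-bis(benzyloxy)-6-methylbenzoate
Conditions: BnBr (2.5 equiv), K2CO3 (4 equiv), DMF, 60 °C
Reagents that add atoms: benzyl bromide BrCc1ccccc1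
Why: Williamson etherification of both phenoxides should proceed cleanly because the warm dipolar solvent breaks the hydrogen bond of the 2-OH to the ester and carbonate leaves the methyl ester intact.

Step 2
Reactants: 2 methyl 2,4-bis(benzyloxy)-6-methylbenzoate; 3 N-methoxy-N-methylacetamide
Product: 6 methyl 2,4-bis(benzyloxy)-6-(2-oxopropyl)benzoate, via benzylic lithio ester 4 (not isolated), via lithium N-methoxyaminal adduct 5 (not isolated)
Conditions: LDA (commercial solution, 1.2 equiv), THF, −78 °C; 3 (1.5 equiv), −78 → −40 °C; AcOH quench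
Reagents that add atoms: none
Why: Lateral lithiation–acylation: LDA removes a benzylic proton of the ortho-toluate (anion stabilized by the ester, whose 2,6-disubstitution blocks self-condensation) and the carbanion adds once to the N-methoxy-N-methylamide, the chelated adduct 5 holding the ketone back until the acidic quench.

Step 3
Reactants: 6 methyl 2,4-bis(benzyloxy)-6-(2-oxopropyl)benzoate
Product: 7 6,8-bis(benzyloxy)-3-methyl-1H-isochromen-1-one
Conditions: p-TsOH·H2O (10 mol %), toluene, 90 °C, 4 Å MS to take up MeOH
Reagents that add atoms: none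
Why: Acid-catalysed enol lactonization: the aryl-conjugated enol of the ketone attacks the neighbouring ester through a six-membered transition state and removal of methanol drives formation of the isocoumarin, whereas acid (unlike base) offers no Dieckmann path to a naphthalenediol and catalytic sulfonic acid in toluene leaves aryl benzyl ethers in place.

Step 4
Reactants: 8 non-1-yne; 9 N-methoxy-N-methylcarbamoyl chloride
Product: 11 N-methoxy-N-methyldec-2-ynamide, via lithium nonynide 10 (not isolated)
Conditions: n-BuLi (1.05 equiv), THF, −78 °C; 9 (1.1 equiv), −78 → 0 °C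
Reagents that add atoms: none
Why: Acylation of a lithium acetylide with a carbamoyl chloride (addition–elimination) should give the alkynyl N-methoxy-N-methylamide directly, since the amide formed is a much weaker electrophile than the acid chloride and is not attacked a second time at −78 °C.

Step 5
Reactants: 7 6,8-bis(benzyloxy)-3-methyl-1H-isochromen-1-one; 11 N-methoxy-N-methyldec-2-ynamide
Product: 14 6,8-bis(benzyloxy)-3-(2-oxoundec-3-yn-1-yl)-1H-isochromen-1-one, via 3-lithiomethyl isocoumarin 12 (not isolated), via lithium N-methoxyaminal adduct 13 (not isolated)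
Conditions: LDA (commercial solution, 1.1 equiv), THF, −78 °C; 11 (1.2 equiv), −78 °C; AcOH–THF quench at −78 °C
Reagents that add atoms: none
Why: Lateral lithiation–acylation: the 3-methyl group is deprotonated to an anion delocalized through C3=C4 into the benzoate (the benzo analogue of a 6-methyl-2-pyranone anion), which reacts at its exocyclic carbon with the amide carbonyl in a 1,2 sense, and the chelated adduct 13 releases the acidic, base-sensitive ynone only in the cold acetic acid quench, which also protonates the liberated hydroxylamine before it can add to the triple bond.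

Step 6
Reactants: 15 methyl acetoacetate
Product: 16 methyl 3-(trimethylsilyloxy)but-2-enoate (E/Z mixture)
Conditions: TMSCl (1.2 equiv), Et3N (1.3 equiv), hexane, rt; filtration, distillation
Reagents that add atoms: chlorotrimethylsilane C[Si](C)(C)Cl
Why: Silyl enol ether formation: the enol of the β-keto ester is O-silylated under amine base, and the double-bond geometry does not matter because this bond becomes the central single bond of the diene.

Step 7
Reactants: 16 methyl 3-(trimethylsilyloxy)but-2-enoate
Product: 18 (Z)-1-methoxy-1,3-bis(trimethylsilyloxy)buta-1,3-diene, via lithium dienolate 17 (not isolated)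
Conditions: LDA (commercial solution, 1.1 equiv), THF, −78 °C; TMSCl (1.2 equiv), −78 → 0 °C; hexane, filtration, used freshly
Reagents that add atoms: chlorotrimethylsilane C[Si](C)(C)Cl
Why: Dienolate silylation: kinetic γ-deprotonation of the vinylogous ester by LDA gives the extended ester enolate 17, which the hard silyl chloride traps on oxygen as the silyl ketene acetal.

Step 8
Reactants: 14 6,8-bis(benzyloxy)-3-(2-oxoundec-3-yn-1-yl)-1H-isochromen-1-one; 18 (Z)-1-methoxy-1,3-bis(trimethylsilyloxy)buta-1,3-diene
Product: 21 6,8-bis(benzyloxy)-3-[2-(2-heptyl-4,6-dihydroxyphenyl)-2-oxoethyl]-1H-isochromen-1-one, via cyclohexadiene cycloadduct 19 (not isolated), via monosilylated resorcinol ketone 20 (not isolated)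
Conditions: 18 (3 equiv), toluene, 0 °C → rt (40 °C if slow); then 1 M HCl, THF, 0 °C → rt
Reagents that add atoms: none
Why: The electron-rich diene adds to the ynone in a normal-demand, asynchronous [4+2] cycloaddition in which its nucleophilic CH2 terminus bonds first to the heptyl-bearing β-carbon (C5–C6) and the ketene-acetal carbon then bonds to the α-carbon (C4a–C8a), giving the 1,4-cyclohexadiene 19. The mixed methyl silyl ketal of 19 should collapse with loss of methoxytrimethylsilane to a dienone that tautomerizes to phenol 20, and the acidic work-up removes the remaining silyl group. The closest known reaction type is the Diels–Alder/aromatization of 1,3-bis(silyloxy) ketene-acetal dienes with alkynones and alkynoates, which gives acylresorcinols and resorcylates. Ring A is closed by an intermolecular [4+2] annulation that forms both ring bonds in one cycloaddition event, and no stereocentre is created. The step needs regioselectivity (heptyl ortho to the acyl group, hydroxyl on the other ortho carbon) and chemoselectivity; the first follows from pairing the most nucleophilic diene terminus with the ynone β-carbon, the second from the ynone being the only electron-poor π bond, since the isocoumarin C3=C4 is an electron-rich enol ether. The enol lactone leaves one enolizable methylene and no free 1,3-diketone that could add to the alkyne, and the excess of diene covers silyl transfer to that methylene, which the acidic work-up reverses.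

Step 9
Reactants: 21 6,8-bis(benzyloxy)-3-[2-(2-heptyl-4,6-dihydroxyphenyl)-2-oxoethyl]-1H-isochromen-1-one
Product: 23 rac-2,4-bis(benzyloxy)-6-[(5-heptyl-2,7-dihydroxy-4-oxo-3,4-dihydro-2H-chromen-2-yl)methyl]benzoic acid, via open-chain diketo acid 22 (not isolated)
Conditions: LiOH·H2O (6 equiv), THF/H2O 3:1 (degassed, no alcohol), 0 °C → rt; 1 M HCl to pH 3–4, 0 °C
Reagents that add atoms: lithium hydroxide [Li+].[OH-]
Why: Saponification of the enol lactone by hydroxide (acyl–oxygen cleavage) frees the carboxylate and the C2 ketone as open-chain 22, and on mild acidification the ring A phenol ortho to the aryl ketone adds to the C2 carbonyl (6-exo hemiketalization) to give the 2-hydroxychromanone, C2 being formed without control as the racemate; water is kept as the only nucleophile because an alkoxide-opened ester could undergo Dieckmann closure to a naphthalenediol.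

Step 10
Reactants: 23 rac-2,4-bis(benzyloxy)-6-[(5-heptyl-2,7-dihydroxy-4-oxo-3,4-dihydro-2H-chromen-2-yl)methyl]benzoic acid
Product: 24 rac-2-[(5-heptyl-2,7-dihydroxy-4-oxo-3,4-dihydro-2H-chromen-2-yl)methyl]-4,6-dihydroxybenzoic acid
Conditions: H2 (1 atm), 10% Pd/C, EtOAc, rt
Reagents that add atoms: none
Why: Catalytic hydrogenolysis of the two aryl benzyl ethers over palladium should be selective because the electron-rich aryl ketone, the carboxylic acid and the hemiketal are inert under neutral hydrogenation at ambient pressure, and the alcohol-free solvent prevents acetal exchange at C2.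

Step 11
Reactants: 24 rac-2-[(5-heptyl-2,7-dihydroxy-4-oxo-3,4-dihydro-2H-chromen-2-yl)methyl]-4,6-dihydroxybenzoic acid
Product: 25 2-{[(2R)-5-heptyl-2,7-dihydroxy-4-oxo-3,4-dihydro-2H-chromen-2-yl]methyl}-4,6-dihydroxybenzoic acid
Conditions: preparative SFC, amylose tris(3,5-dimethylphenylcarbamate) phase, CO2/i-PrOH (0.1% HCO2H), 25 °C; fractions evaporated below 25 °C
Reagents that add atoms: none
Why: Chromatographic resolution on a polysaccharide chiral stationary phase: no stereocentre is created, the (2R) enantiomer is separated from its antipode by diastereomeric adsorption and assigned by comparison of its ECD curve with the calculated one, and the (2S) fraction can be returned to the racemate through base-catalysed ring–chain equilibration and re-injected.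

Compound list
1 | methyl orsellinate (methyl 2,4-dihydroxy-6-methylbenzoate) | COC(=O)c1c(C)cc(O)cc1O | starting material
2 | methyl 2,4-bis(benzyloxy)-6-methylbenzoate | COC(=O)c1c(C)cc(OCc2ccccc2)cc1OCc1ccccc1 | intermediate
3 | N-methoxy-N-methylacetamide | CC(=O)N(C)OC | starting material
4 | methyl 2,4-bis(benzyloxy)-6-(lithiomethyl)benzoate | COC(=O)c1c(C[Li])cc(OCc2ccccc2)cc1OCc1ccccc1 | intermediate
5 | lithium N-methoxyaminal adduct of 4 and 3 (racemic) | COC(=O)c1c(CC(C)(O[Li])N(C)OC)cc(OCc2ccccc2)cc1OCc1ccccc1 | intermediate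
6 | methyl 2,4-bis(benzyloxy)-6-(2-oxopropyl)benzoate | COC(=O)c1c(CC(C)=O)cc(OCc2ccccc2)cc1OCc1ccccc1 | intermediate
7 | 6,8-bis(benzyloxy)-3-methyl-1H-isochromen-1-one | CC1=Cc2cc(OCc3ccccc3)cc(OCc3ccccc3)c2C(=O)O1 | intermediate
8 | non-1-yne | CCCCCCCC#C | starting material
9 | N-methoxy-N-methylcarbamoyl chloride | CON(C)C(=O)Cl | starting material
10 | lithium non-1-yn-1-ide | CCCCCCCC#C[Li] | intermediate
11 | N-methoxy-N-methyldec-2-ynamide | CCCCCCCC#CC(=O)N(C)OC | intermediate
12 | 6,8-bis(benzyloxy)-3-(lithiomethyl)-1H-isochromen-1-one | [Li]CC1=Cc2cc(OCc3ccccc3)cc(OCc3ccccc3)c2C(=O)O1 | intermediate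
13 | lithium N-methoxyaminal adduct of 12 and 11 (racemic) | CCCCCCCC#CC(O[Li])(CC1=Cc2cc(OCc3ccccc3)cc(OCc3ccccc3)c2C(=O)O1)N(C)OC | intermediate
14 | 6,8-bis(benzyloxy)-3-(2-oxoundec-3-yn-1-yl)-1H-isochromen-1-one | CCCCCCCC#CC(=O)CC1=Cc2cc(OCc3ccccc3)cc(OCc3ccccc3)c2C(=O)O1 | intermediate
15 | methyl acetoacetate | COC(=O)CC(C)=O | starting material
16 | methyl 3-(trimethylsilyloxy)but-2-enoate (E/Z mixture) | COC(=O)C=C(C)O[Si](C)(C)C | intermediate
17 | lithium (E)-1-methoxy-3-(trimethylsilyloxy)buta-1,3-dien-1-olate | C=C(O[Si](C)(C)C)/C=C(/OC)O[Li] | intermediate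
18 | (Z)-1-methoxy-1,3-bis(trimethylsilyloxy)buta-1,3-diene | C=C(O[Si](C)(C)C)/C=C(/OC)O[Si](C)(C)C | intermediate
19 | 6,8-bis(benzyloxy)-3-{2-[2-heptyl-6-methoxy-4,6-bis(trimethylsilyloxy)cyclohexa-1,4-dien-1-yl]-2-oxoethyl}-1H-isochromen-1-one (racemic) | CCCCCCCC1=C(C(=O)CC2=Cc3cc(OCc4ccccc4)cc(OCc4ccccc4)c3C(=O)O2)C(OC)(O[Si](C)(C)C)C=C(O[Si](C)(C)C)C1 | intermediate
20 | 6,8-bis(benzyloxy)-3-{2-[2-heptyl-6-hydroxy-4-(trimethylsilyloxy)phenyl]-2-oxoethyl}-1H-isochromen-1-one | CCCCCCCc1cc(O[Si](C)(C)C)cc(O)c1C(=O)CC1=Cc2cc(OCc3ccccc3)cc(OCc3ccccc3)c2C(=O)O1 | intermediate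
21 | 6,8-bis(benzyloxy)-3-[2-(2-heptyl-4,6-dihydroxyphenyl)-2-oxoethyl]-1H-isochromen-1-one | CCCCCCCc1cc(O)cc(O)c1C(=O)CC1=Cc2cc(OCc3ccccc3)cc(OCc3ccccc3)c2C(=O)O1 | intermediate
22 | 2,4-bis(benzyloxy)-6-[4-(2-heptyl-4,6-dihydroxyphenyl)-2,4-dioxobutyl]benzoic acid | CCCCCCCc1cc(O)cc(O)c1C(=O)CC(=O)Cc1cc(OCc2ccccc2)cc(OCc2ccccc2)c1C(=O)O | intermediate
23 | rac-2,4-bis(benzyloxy)-6-[(5-heptyl-2,7-dihydroxy-4-oxo-3,4-dihydro-2H-chromen-2-yl)methyl]benzoic acid | CCCCCCCc1cc(O)cc2c1C(=O)CC(O)(Cc1cc(OCc3ccccc3)cc(OCc3ccccc3)c1C(=O)O)O2 | intermediate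
24 | rac-2-[(5-heptyl-2,7-dihydroxy-4-oxo-3,4-dihydro-2H-chromen-2-yl)methyl]-4,6-dihydroxybenzoic acid | CCCCCCCc1cc(O)cc2c1C(=O)CC(O)(Cc1cc(O)cc(O)c1C(=O)O)O2 | intermediate
25 | 2-{[(2R)-5-heptyl-2,7-dihydroxy-4-oxo-3,4-dihydro-2H-chromen-2-yl]methyl}-4,6-dihydroxybenzoic acid | CCCCCCCc1cc(O)cc2c1C(=O)C[C@@](O)(Cc1cc(O)cc(O)c1C(=O)O)O2 | target

Total step count: 11
Longest linear sequence: 8 steps (steps 1, 2, 3, 5, 8, 9, 10, 11)

Steps most likely to fail

1. Step 8. Silyl transfer from the ketene acetal to the enolizable methylene may turn the ynone into a silyl dienol ether that no longer acts as a dienophile, or the addition may stop after the first C–C bond and not close the ring. The fallback gives up the cycloaddition and brings ring A in as a preformed arene; it sets out from 7 and comes back to the route at 24. Commercial 5-heptylresorcinol (CCCCCCCc1cc(O)cc(O)c1) would be formylated under Vilsmeier–Haack conditions (POCl3, DMF, then aqueous hydrolysis) to 2,4-dihydroxy-6-heptylbenzaldehyde F1 and benzylated (BnBr, K2CO3, DMF) to 2,4-bis(benzyloxy)-6-heptylbenzaldehyde F2. Anion 12, generated from 7 as in step 5, would add to F2 to give rac-6,8-bis(benzyloxy)-3-{2-[2,4-bis(benzyloxy)-6-heptylphenyl]-2-hydroxyethyl}-1H-isochromen-1-one F3. Dess–Martin oxidation would give 6,8-bis(benzyloxy)-3-{2-[2,4-bis(benzyloxy)-6-heptylphenyl]-2-oxoethyl}-1H-isochromen-1-one F4. Aqueous LiOH in THF would open the lactone to 2,4-bis(benzyloxy)-6-{4-[2,4-bis(benzyloxy)-6-heptylphenyl]-2,4-dioxobutyl}benzoic acid F5, and hydrogenolysis of all four benzyl ethers (H2, Pd/C, EtOAc) would give 24.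

2. Step 5. The delocalized anion may add in a conjugate sense to the alkynyl amide, may be quenched by proton transfer, or the adduct may collapse early to the enolizable ynone, which then consumes unreacted anion. The fallback forms the C–C bond at the alcohol oxidation level and oxidizes afterwards; it sets out from 7 (with 8) and comes back at 14. Alkyne 8 would be lithiated (n-BuLi, THF, −78 °C) and formylated with DMF to dec-2-ynal F6. Anion 12 would add 1,2 to F6 at −78 °C to give rac-6,8-bis(benzyloxy)-3-(2-hydroxyundec-3-yn-1-yl)-1H-isochromen-1-one F7, whose alkoxide is not acidic and cannot quench the anion. Dess–Martin periodinane (NaHCO3, CH2Cl2, 0 °C) would oxidize F7 to 14.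

3. Step 11. The enantiomers may be insufficiently resolved, or C2 may epimerize on the column or during evaporation through ring–chain tautomerism, so that the collected fraction loses enantiomeric purity. The fallback is a crystallization-induced diastereomer transformation that uses this lability; it sets out from 24 and comes back at 25. Racemate 24 and cinchonidine or cinchonine (1 equiv, the one that delivers the (2R) salt) would be crystallized from EtOAc/MeCN so that the less soluble salt, cinchonidinium or cinchoninium 2-{[(2R)-5-heptyl-2,7-dihydroxy-4-oxo-3,4-dihydro-2H-chromen-2-yl]methyl}-4,6-dihydroxybenzoate F8, deposits while the tertiary amine equilibrates C2 in solution through the open diketone. A tertiary amine is chosen because a primary amine would condense with the open-chain 1,3-diketone. The choice between the two pseudo-enantiomeric alkaloids would be made by trial. Partition of F8 between EtOAc and cold 0.5 M HCl would give 25.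

Further compounds
F1 | step 8 | 2,4-dihydroxy-6-heptylbenzaldehyde | CCCCCCCc1cc(O)cc(O)c1C=O
F2 | step 8 | 2,4-bis(benzyloxy)-6-heptylbenzaldehyde | CCCCCCCc1cc(OCc2ccccc2)cc(OCc2ccccc2)c1C=O
F3 | step 8 | rac-6,8-bis(benzyloxy)-3-{2-[2,4-bis(benzyloxy)-6-heptylphenyl]-2-hydroxyethyl}-1H-isochromen-1-one | CCCCCCCc1cc(OCc2ccccc2)cc(OCc2ccccc2)c1C(O)CC1=Cc2cc(OCc3ccccc3)cc(OCc3ccccc3)c2C(=O)O1
F4 | step 8 | 6,8-bis(benzyloxy)-3-{2-[2,4-bis(benzyloxy)-6-heptylphenyl]-2-oxoethyl}-1H-isochromen-1-one | CCCCCCCc1cc(OCc2ccccc2)cc(OCc2ccccc2)c1C(=O)CC1=Cc2cc(OCc3ccccc3)cc(OCc3ccccc3)c2C(=O)O1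
F5 | step 8 | 2,4-bis(benzyloxy)-6-{4-[2,4-bis(benzyloxy)-6-heptylphenyl]-2,4-dioxobutyl}benzoic acid | CCCCCCCc1cc(OCc2ccccc2)cc(OCc2ccccc2)c1C(=O)CC(=O)Cc1cc(OCc2ccccc2)cc(OCc2ccccc2)c1C(=O)O
F6 | step 5 | dec-2-ynal | CCCCCCCC#CC=O
F7 | step 5 | rac-6,8-bis(benzyloxy)-3-(2-hydroxyundec-3-yn-1-yl)-1H-isochromen-1-one | CCCCCCCC#CC(O)CC1=Cc2cc(OCc3ccccc3)cc(OCc3ccccc3)c2C(=O)O1
F8 | step 11 | cinchonidinium or cinchoninium 2-{[(2R)-5-heptyl-2,7-dihydroxy-4-oxo-3,4-dihydro-2H-chromen-2-yl]methyl}-4,6-dihydroxybenzoate (cation drawn without its configuration) | CCCCCCCc1cc(O)cc2c1C(=O)C[C@@](O)(Cc1cc(O)cc(O)c1C(=O)[O-])O2.C=CC1C[NH+]2CCC1CC2C(c1ccnc2ccccc12)O
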